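**The flat end.** Read the flat end of a run before anything else, since two amounts can be compared there without any model.

| flask | starting material | second substrate | gas | remark | time |
|---|---|---|---|---|---|
| alder | 0.20 M | 1 equiv | 14 mM (held) | the very flask that is asked about, followed so far |  |
| maple | 0.10 M | 1 equiv | 14 mM (held) | run made earlier |  |
| flask | 0.20 M | 1.00 equiv | 14 mM (held) |  | 15 d |

| run | time / d | target / % | starting material / % |
|---|---|---|---|
| alder | 0.625 | 43.2 | 55.6 |
| alder | 1.04 | 65.0 | 37.7 |
| alder | 2.00 | 89.1 | 14.0 |
| alder | 4.00 | 92.0 | 7.1 |
| alder | 8.00 | 93.0 | 6.0 |
| maple | 1.04 | 70.9 | 31.0 |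
| maple | 2.50 | 91.4 | 6.7 |
| maple | 5.00 | 96.2 | 4.9 |
| maple | 8.00 | 94.8 | 6.6 |
| maple | 10.0 | 95.6 | 3.9 |

(readings scatter by 1 percentage point)

- at the start none of the gas is in solution
- the reaction counts as stopped when no species that holds the starting material changes by six tenths of a point or more over the second half of the time

- which holds at 15 d: what has brought the reaction to rest, or that it has not come to rest (all of the starting material has reacted / forward and back rates have come level / it is still moving)
- target at 15 d, in percent of the starting material charged

**Two amounts.** I followed one molecule of starting material, which I took to cross to target and cross back, so I looked at how the charge divided between those two forms late in a run. I kept the rest ratio ρ, target over starting material once both stop moving (an apparent equilibrium constant). The maple readings from 5.00 d to 10.0 d stayed level within the scatter, and pooled they gave ρ = 18.6. Alder's last reading gave 15.5, but with starting material at 6.0% and a scatter of 1 percentage point it did not separate from maple. I therefore carried ρ to alder, although alder was charged twice as strongly, and reckoned target as ρ/(1+ρ) = 94.9%.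

**The forecast.** It answered that forward and back rates have come level, with target 93.6%, holding that “A stop at a finite residue, flat for days, points to a balance between forward and back rates”. My figure stood 1.3 points higher.

**The result.** In alder at 15 d, forward and back rates have come level, with target 95.1%.

    2 reagent → self-condensation product (k = 0.800 M⁻¹ h⁻¹)
    gas ⇌ reagent, rate k2*(csat - [reagent]) (kL = 2.70 h⁻¹)
    second substrate + reagent ⇌ second product (K = 370 M⁻¹, k = 3.80 M⁻¹ h⁻¹)
    starting material + reagent ⇌ target (K = 1400 M⁻¹, k = 4.20 M⁻¹ h⁻¹)

**The neighbour.** Alder ended with 4.9% of its starting material, a rest ratio of 19.4, and the equilibrium constant of the target step, 1400 M⁻¹, times reagent at 0.0139 M comes to 19.5. The neighbour charged with 0.50 M of starting material held reagent at 0.0139 M, 4.9% of its starting material and 95.1% target at 15.0 d, a rest ratio of 19.4.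

The readings come from a simulation with made-up constants, and the scatter is random.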